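A direct plan would link phlorobutyrophenone A1 to ring B by quinone methide alkylation (dimer A2), make sulfone A3 via a Mannich base, add hydroxyacetone A4 to the ring A quinone methide from A3 under chiral enamine catalysis (α-hydroxy ketone A5) and finish by Wittig methylenation. Its weakest steps would be:
- the enamine addition, which would have to set C2′ on the donor carbon with an unsubstituted methylene quinone methide, without precedent and against a racemic background;
- the Wittig methylenation, which would expose an enolisable α-hydroxy ketone and five phenols to excess basic ylide, with risk of epimerisation at C2′;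
- the Mannich–sulfinate exchange to A3, which would add two operations but no bond of the target.

The side chain on ring A, C1′H2–C2′H(OH)–C3′(CH3)=CH2, is the ring-opened form of a 2,2-dimethyloxirane, that is, of epoxidised prenol. The route therefore cuts the bond between ring A and C1′ with ring A as the nucleophile: ortho-lithiated 1,3,5-tris(methoxymethoxy)benzene displaces triflate from the Katsuki–Sharpless epoxide of prenol. This one operation joins the whole C5 chain and imports C2′ with its C–O bond in place; a base-mediated oxirane isomerisation then unveils the isopropenyl carbinol. No stereocentre is made on a polyphenol, no olefination is needed, and the methylene bridge is formed last in one quinone methide coupling, so the enamine addition, the Wittig step and the sulfone detour all disappear.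

Key step: step 4

Remark: 3-methylbut-2-en-1-ol and 2-methylphloroglucinol are taken as commercial; side-chain carbons are called C1′ (benzylic CH2), C2′ (carbinol), C3′ and C4′ (=CH2), and in 10 and 11 the butanoyl group is on C1, the side chain on C3 and the free ring position is C5.

**Step 1**
Reactants: 1 phloroglucinol (benzene-1,3,5-triol)
Product: 2 1,3,5-tris(methoxymethoxy)benzene
Conditions: NaH (3.5 equiv), MOMCl (3.5 equiv), DMF, 0 °C → rt
Reagents that add atoms: chloromethyl methyl ether, COCCl
Why: Williamson ether synthesis on the tris-phenoxide with a hard chloromethyl ether should give the tris-acetal, which masks the acidic phenols and supplies the directing groups for the two later ortho-lithiations.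

**Step 2**
Reactants: 3 3-methylbut-2-en-1-ol (prenol)
Product: 4 [(2R)-3,3-dimethyloxiran-2-yl]methanol
Conditions: Ti(OiPr)4 (5 mol %), D-(−)-diisopropyl tartrate (6 mol %), t-BuOOH (1.5 equiv, in isooctane), 4 Å molecular sieves, CH2Cl2, −20 °C; non-aqueous work-up, distillation
Reagents that add atoms: tert-butyl hydroperoxide, CC(C)(C)OO
Why: Katsuki–Sharpless asymmetric epoxidation, in which the allylic alcohol and the peroxide are bound to the titanium tartrate and the D-(−)-tartrate directs oxygen transfer to the alkene face that gives the (2R)-oxirane (L-(+)-tartrate gives the (2S) series with allylic alcohols of this pattern), so that C2′ of the target is set here by the ligand.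

**Step 3**
Reactants: 4 [(2R)-3,3-dimethyloxiran-2-yl]methanol
Product: 5 [(2R)-3,3-dimethyloxiran-2-yl]methyl trifluoromethanesulfonate
Conditions: Tf2O (1.05 equiv), 2,6-lutidine (1.2 equiv), CH2Cl2, −78 °C; cold filtration through silica, used at once
Reagents that add atoms: trifluoromethanesulfonic anhydride, O=S(=O)(OS(=O)(=O)C(F)(F)F)C(F)(F)F
Why: O-Triflation of the primary alcohol with a hindered base at −78 °C should leave the oxirane and the stereocentre untouched, so the configuration stays (R).

**Step 4**
Reactants: 2 1,3,5-tris(methoxymethoxy)benzene; 5 [(2R)-3,3-dimethyloxiran-2-yl]methyl trifluoromethanesulfonate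
Product: 7 (3R)-2,2-dimethyl-3-{[2,4,6-tris(methoxymethoxy)phenyl]methyl}oxirane, via aryllithium 6 (not isolated)
Conditions: 2 (1.3 equiv), n-BuLi (1.25 equiv), THF, 0 °C; CuBr·SMe2 (10 mol %), −78 °C; then 5 (1.0 equiv), −78 → −30 °C
Reagents that add atoms: none
Why: Directed ortho-metalation removes the ring proton of 2 that lies between two methoxymethoxy groups (the three ring protons are equivalent), and the aryl carbanion of 6, with a catalytic amount of monovalent copper, displaces triflate from the primary carbon C1′ of 5 in an SN2 reaction, which makes the bond between ring A and C1′. The closest known reaction types are the copper-catalysed substitution of glycidyl-type epoxy triflates by organomagnesium reagents with the oxirane left intact, and the alkylation of this same aryllithium by prenyl bromide. No ring is closed. No stereocentre is created: C2′ arrives from 4 with its C–O bond in place, the new bond is made on the neighbouring CH2, and the CIP order at C2′ (O > C3′ > C1′ > H) is unchanged, so it stays (R). The step needs attack at C1′ and not at the oxirane, which is secured because triflate leaves already at −78 °C while both oxirane carbons are hindered (C3′ is fully substituted, C2′ is secondary and flanked by it). Only one alkylation can occur, because 6 is a monoanion and 5 is the limiting reagent.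

**Step 5**
Reactants: 7 (3R)-2,2-dimethyl-3-{[2,4,6-tris(methoxymethoxy)phenyl]methyl}oxirane
Product: 8 (2R)-3-methyl-1-[2,4,6-tris(methoxymethoxy)phenyl]but-3-en-2-ol
Conditions: 2,2,6,6-tetramethylpiperidine (3 equiv), n-BuLi (3 equiv), Et2AlCl (3 equiv), toluene, 0 °C, to give Et2Al(NC9H18); then 7, 0 °C → rt; aq. KNaC4H4O6 (potassium sodium tartrate)
Reagents that add atoms: none
Why: Aluminium amide-mediated isomerisation of an epoxide to an allylic alcohol, in which aluminium binds the oxirane oxygen and the amide removes a methyl proton through a cyclic syn transition state as the tertiary C3′–O bond breaks, so the C2′–O bond and the (R) configuration are untouched, while loss of a benzylic C1′ proton would need cleavage of the secondary C2′–O bond and is disfavoured.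

**Step 6**
Reactants: 8 (2R)-3-methyl-1-[2,4,6-tris(methoxymethoxy)phenyl]but-3-en-2-ol
Product: 10 1-{3-[(2R)-2-hydroxy-3-methylbut-3-en-1-yl]-2,4,6-tris(methoxymethoxy)phenyl}butan-1-one, via ring-lithiated lithium alkoxide 9 (not isolated)
Conditions: n-BuLi (2.3 equiv), THF, 0 °C; N-methoxy-N-methylbutanamide (1.5 equiv), −78 → 0 °C; aq. NH4Cl
Reagents that add atoms: N-methoxy-N-methylbutanamide, CCCC(=O)N(C)OC
Why: Directed ortho-metalation followed by Weinreb ketone synthesis: the first equivalent of n-BuLi forms the lithium alkoxide, the second removes one of the two equivalent ring protons flanked by two methoxymethoxy groups, and the aryllithium adds only once to the amide because the chelated tetrahedral adduct survives until work-up, with C2′ not involved.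

**Step 7**
Reactants: 10 1-{3-[(2R)-2-hydroxy-3-methylbut-3-en-1-yl]-2,4,6-tris(methoxymethoxy)phenyl}butan-1-one
Product: 11 1-{2,4,6-trihydroxy-3-[(2R)-2-hydroxy-3-methylbut-3-en-1-yl]phenyl}butan-1-one
Conditions: HCl (0.5 M in MeOH), rt
Reagents that add atoms: none
Why: Acid-catalysed transacetalisation of the three aryl methoxymethyl ethers to dimethoxymethane should free the phenols under conditions that ortho-prenylphenols tolerate, and the isopropenyl group here is less basic still because of the adjacent C2′–O bond, so neither chroman formation nor ionisation at C2′ is expected and the configuration is kept.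

**Step 8**
Reactants: 12 2-methylphloroglucinol (2-methylbenzene-1,3,5-triol)
Product: 13 1-(2,4,6-trihydroxy-3-methylphenyl)ethan-1-one
Conditions: AcOH (1.1 equiv), BF3·OEt2 (solvent), 90 °C; aq. NaOAc work-up
Reagents that add atoms: acetic acid, CC(=O)O
Why: BF3-mediated Friedel–Crafts C-acylation should give a single mono-ketone, because the two free ring positions of 12 are equivalent and the chelated product is deactivated.

**Step 9**
Reactants: 13 1-(2,4,6-trihydroxy-3-methylphenyl)ethan-1-one
Product: 14 1-(2,6-dihydroxy-4-methoxy-3-methylphenyl)ethan-1-one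
Conditions: Me2SO4 (1.05 equiv), K2CO3 (1.1 equiv), acetone, reflux
Reagents that add atoms: dimethyl sulfate, COS(=O)(=O)OC
Why: Williamson O-methylation should select the hydroxyl para to the acetyl group, which is the most acidic one and the only one not hydrogen-bonded to the ketone.

**Step 10**
Reactants: 14 1-(2,6-dihydroxy-4-methoxy-3-methylphenyl)ethan-1-one
Product: 15 1-{3-[(dimethylamino)methyl]-2,6-dihydroxy-4-methoxy-5-methylphenyl}ethan-1-one
Conditions: Me2NCH2NMe2 (1.2 equiv), CH2Cl2, rt
Reagents that add atoms: bis(dimethylamino)methane, CN(C)CN(C)C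
Why: Phenolic Mannich reaction at the only unsubstituted ring carbon, which lies ortho to a hydroxyl group.

**Step 11**
Reactants: 15 1-{3-[(dimethylamino)methyl]-2,6-dihydroxy-4-methoxy-5-methylphenyl}ethan-1-one; 11 1-{2,4,6-trihydroxy-3-[(2R)-2-hydroxy-3-methylbut-3-en-1-yl]phenyl}butan-1-one
Product: 17 1-{3-[(3-acetyl-2,4-dihydroxy-6-methoxy-5-methylphenyl)methyl]-2,4,6-trihydroxy-5-[(2R)-2-hydroxy-3-methylbut-3-en-1-yl]phenyl}butan-1-one (the target), via ring B o-quinone methide 16 (not isolated)
Conditions: 15 (1.0 equiv), 11 (1.05 equiv), 1,4-dioxane, 90 °C, N2 sweep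
Reagents that add atoms: none
Why: Thermal retro-Mannich (E1cB) loss of dimethylamine should give o-quinone methide 16, which is trapped by Friedel–Crafts-type conjugate addition of C5 of 11, its only unsubstituted ring carbon and ortho or para to three hydroxyl groups, so over-alkylation is impossible and the remote stereocentre C2′ stays (R).

**Compound list**
1 | phloroglucinol (benzene-1,3,5-triol) | Oc1cc(O)cc(O)c1 | starting material
2 | 1,3,5-tris(methoxymethoxy)benzene | COCOc1cc(OCOC)cc(OCOC)c1 | intermediate
3 | 3-methylbut-2-en-1-ol (prenol) | CC(C)=CCO | starting material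
4 | [(2R)-3,3-dimethyloxiran-2-yl]methanol | CC1(C)O[C@@H]1CO | intermediate
5 | [(2R)-3,3-dimethyloxiran-2-yl]methyl trifluoromethanesulfonate | CC1(C)O[C@@H]1COS(=O)(=O)C(F)(F)F | intermediate
6 | [2,4,6-tris(methoxymethoxy)phenyl]lithium | [Li]c1c(OCOC)cc(OCOC)cc1OCOC | intermediate
7 | (3R)-2,2-dimethyl-3-{[2,4,6-tris(methoxymethoxy)phenyl]methyl}oxirane | CC1(C)O[C@@H]1Cc1c(OCOC)cc(OCOC)cc1OCOC | intermediate
8 | (2R)-3-methyl-1-[2,4,6-tris(methoxymethoxy)phenyl]but-3-en-2-ol | C=C(C)[C@H](O)Cc1c(OCOC)cc(OCOC)cc1OCOC | intermediate
9 | lithium (2R)-1-[3-lithio-2,4,6-tris(methoxymethoxy)phenyl]-3-methylbut-3-en-2-olate | [Li+].C=C(C)[C@H]([O-])Cc1c(OCOC)cc(OCOC)c([Li])c1OCOC | intermediate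
10 | 1-{3-[(2R)-2-hydroxy-3-methylbut-3-en-1-yl]-2,4,6-tris(methoxymethoxy)phenyl}butan-1-one | C=C(C)[C@H](O)Cc1c(OCOC)cc(OCOC)c(C(=O)CCC)c1OCOC | intermediate
11 | 1-{2,4,6-trihydroxy-3-[(2R)-2-hydroxy-3-methylbut-3-en-1-yl]phenyl}butan-1-one | C=C(C)[C@H](O)Cc1c(O)cc(O)c(C(=O)CCC)c1O | intermediate
12 | 2-methylphloroglucinol (2-methylbenzene-1,3,5-triol) | Cc1c(O)cc(O)cc1O | starting material
13 | 1-(2,4,6-trihydroxy-3-methylphenyl)ethan-1-one | CC(=O)c1c(O)cc(O)c(C)c1O | intermediate
14 | 1-(2,6-dihydroxy-4-methoxy-3-methylphenyl)ethan-1-one | CC(=O)c1c(O)cc(OC)c(C)c1O | intermediate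
15 | 1-{3-[(dimethylamino)methyl]-2,6-dihydroxy-4-methoxy-5-methylphenyl}ethan-1-one | CC(=O)c1c(O)c(CN(C)C)c(OC)c(C)c1O | intermediate
16 | 2-acetyl-3-hydroxy-5-methoxy-4-methyl-6-methylidenecyclohexa-2,4-dien-1-one (ring B o-quinone methide) | C=C1C(=O)C(C(C)=O)=C(O)C(C)=C1OC | intermediate
17 | 1-{3-[(3-acetyl-2,4-dihydroxy-6-methoxy-5-methylphenyl)methyl]-2,4,6-trihydroxy-5-[(2R)-2-hydroxy-3-methylbut-3-en-1-yl]phenyl}butan-1-one | C=C(C)[C@H](O)Cc1c(O)c(Cc2c(O)c(C(C)=O)c(O)c(C)c2OC)c(O)c(C(=O)CCC)c1O | target

Total step count: 11. Longest linear sequence: 7 steps (steps 2, 3, 4, 5, 6, 7 and 11, from 3-methylbut-2-en-1-ol).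

**Steps most likely to fail**

Step 4 could suffer from attack of the aryllithium on the oxirane or at sulfur, or from decomposition of the triflate before it is coupled. The fallback would set out from 6 and alkylate it with 1-bromo-3-methylbut-2-ene (CuI cat., THF, −78 °C → rt) to give 1,3,5-tris(methoxymethoxy)-2-(3-methylbut-2-en-1-yl)benzene F1. A Shi epoxidation of its trisubstituted alkene (D-fructose-derived ketone, Oxone (2KHSO5·KHSO4·K2SO4), K2CO3, MeCN–dimethoxymethane–H2O, 0 °C) would then set C2′ by reagent control; the spiro transition state of this ketone is expected to give the (R)-oxirane. The fallback would come back to the route at 7.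

Step 5 could suffer from proton abstraction at the benzylic carbon C1′, which would give the conjugated tertiary alcohol, or from cleavage of methoxymethyl ethers by the aluminium reagent. The fallback would set out from 7 and change the mechanism from a base-mediated to a radical elimination. Cp2TiCl, made from Cp2TiCl2 and Mn dust in THF at rt, would open the oxirane homolytically at C3′ with trivalent titanium on oxygen, and a second Cp2TiCl would take a hydrogen atom from a methyl group of the tertiary radical. The benzylic hydrogens are not β to the radical and cannot be lost. The fallback would come back at 8 and make no new compound.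

Step 6 could suffer from enolisation of the Weinreb amide by the hindered aryllithium, or from incomplete ring lithiation next to the alkoxide. The fallback would set out from 8 and silylate the alcohol (TBSCl, imidazole, DMF) to the tert-butyldimethylsilyl ether F2. Lithiation (n-BuLi, THF, 0 °C) would give the aryllithium F3, addition of butanal the benzylic alcohol F4 as a pair of epimers, and oxidation with Dess–Martin periodinane the ketone F5. The methanolic HCl of step 7 would then remove the silyl group together with the three methoxymethyl groups, so the fallback would come back at 11.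

**Further compounds**
F1 | step 4 | 1,3,5-tris(methoxymethoxy)-2-(3-methylbut-2-en-1-yl)benzene | CC(C)=CCc1c(OCOC)cc(OCOC)cc1OCOC
F0 | step 5 | none | none
F2 | step 6 | tert-butyl(dimethyl){[(2R)-3-methyl-1-[2,4,6-tris(methoxymethoxy)phenyl]but-3-en-2-yl]oxy}silane | C=C(C)[C@H](O[Si](C)(C)C(C)(C)C)Cc1c(OCOC)cc(OCOC)cc1OCOC
F3 | step 6 | {3-[(2R)-2-{[tert-butyl(dimethyl)silyl]oxy}-3-methylbut-3-en-1-yl]-2,4,6-tris(methoxymethoxy)phenyl}lithium | [Li]c1c(OCOC)cc(OCOC)c(C[C@@H](O[Si](C)(C)C(C)(C)C)C(C)=C)c1OCOC
F4 | step 6 | 1-{3-[(2R)-2-{[tert-butyl(dimethyl)silyl]oxy}-3-methylbut-3-en-1-yl]-2,4,6-tris(methoxymethoxy)phenyl}butan-1-ol (both epimers at the new carbinol carbon) | CCCC(O)c1c(OCOC)cc(OCOC)c(C[C@@H](O[Si](C)(C)C(C)(C)C)C(C)=C)c1OCOC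
F5 | step 6 | 1-{3-[(2R)-2-{[tert-butyl(dimethyl)silyl]oxy}-3-methylbut-3-en-1-yl]-2,4,6-tris(methoxymethoxy)phenyl}butan-1-one | CCCC(=O)c1c(OCOC)cc(OCOC)c(C[C@@H](O[Si](C)(C)C(C)(C)C)C(C)=C)c1OCOC
A1 | direct plan | 1-(2,4,6-trihydroxyphenyl)butan-1-one | CCCC(=O)c1c(O)cc(O)cc1O
A2 | direct plan | 1-{3-[(3-acetyl-2,4-dihydroxy-6-methoxy-5-methylphenyl)methyl]-2,4,6-trihydroxyphenyl}butan-1-one | CCCC(=O)c1c(O)cc(O)c(Cc2c(O)c(C(C)=O)c(O)c(C)c2OC)c1O
A3 | direct plan | 1-{3-[(3-acetyl-2,4-dihydroxy-6-methoxy-5-methylphenyl)methyl]-2,4,6-trihydroxy-5-[(4-methylbenzenesulfonyl)methyl]phenyl}butan-1-one | CCCC(=O)c1c(O)c(CS(=O)(=O)c2ccc(C)cc2)c(O)c(Cc2c(O)c(C(C)=O)c(O)c(C)c2OC)c1O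
A4 | direct plan | 1-hydroxypropan-2-one (hydroxyacetone) | CC(=O)CO
A5 | direct plan | 1-{3-[(3-acetyl-2,4-dihydroxy-6-methoxy-5-methylphenyl)methyl]-2,4,6-trihydroxy-5-[(2R)-2-hydroxy-3-oxobutyl]phenyl}butan-1-one | CC(=O)[C@H](O)Cc1c(O)c(Cc2c(O)c(C(C)=O)c(O)c(C)c2OC)c(O)c(C(=O)CCC)c1O
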